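## Retrosynthetic overview

1. Locants: ring C1 (quaternary), C2 (C=O), C3=C4, C5 (C=O), C6 (CH2); chain C1'–C16'. Feature used: C2(=O)–C1–CH2–CO2Me is a γ-keto ester (1,4-dicarbonyl, Stetter retron). The acetate arm on C1 also lies 1,3 to the C5 oxygen, so both can be tied into one δ-lactone.
2. Key disconnection C1–C2: intramolecular Stetter reaction of the C2 aldehyde onto C1 of a 4-alkyl-6-(3-oxopropyl)-5,6-dihydropyran-2-one. It closes the only carbocycle, makes the quaternary carbon, and relays its configuration from the C5–O stereocentre, which is later oxidised away to the C5 ketone.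
3. C1–C1' is cut next: Stille coupling of a 4-stannyl dihydropyranone with the intact (E)-allylic acetate. The lactone comes from (S)-1,2-epoxy-5-hexene and methyl propiolate.
4. Chain: farnesyl acetate, terminal allylic oxidation, anti-selective γ-borylallylboration (12'S,13'R), cross metathesis.
5. Ring order: dihydropyranone (step 7), carbocycle as 2-oxabicyclo[3.3.1]nonane (step 10), lactone opened (step 11), enedione (step 12).

Key step: step 10

Assumption: compounds 1, 4, 8, 11 and 12 are taken as commercial, and (+)-Ipc2BH is made as a reagent from (−)-α-pinene and BH3·SMe2.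

Abbreviation: A = (2E,6E,10E,12S,13R)-12,13-bis(tert-butyldimethylsilyloxy)-3,7,11,15-tetramethylhexadeca-2,6,10,14-tetraen-1-yl.

## Route

Step 1
Reactants: 1 (2E,6E)-farnesyl acetate
Product: 2 (2E,6E,10E)-12-hydroxy-3,7,11-trimethyldodeca-2,6,10-trien-1-yl acetate
Conditions: SeO2 (0.1 equiv), t-BuOOH, salicylic acid (0.1 equiv), CH2Cl2, 0 °C to rt
Reagents that add atoms: selenium dioxide (catalytic O carrier), O=[Se]=O; tert-butyl hydroperoxide, CC(C)(C)OO
Why: Riley allylic oxidation (ene reaction followed by a [2,3]-sigmatropic shift) should attack the most electron-rich and least hindered terminal isopropylidene group and hydroxylate its (E)-methyl group, while the C2' olefin is deactivated by the allylic acetate.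

Step 2
Reactants: 2 (2E,6E,10E)-12-hydroxy-3,7,11-trimethyldodeca-2,6,10-trien-1-yl acetate
Product: 3 (2E,6E,10E)-3,7,11-trimethyl-12-oxododeca-2,6,10-trien-1-yl acetate
Conditions: activated MnO2 (excess), CH2Cl2, rt
Reagents that add atoms: none
Why: Heterogeneous MnO2 oxidation is selective for the allylic alcohol and should stop at the (E)-enal without touching the acetate or the olefins.

Step 3
Reactants: 3 (2E,6E,10E)-3,7,11-trimethyl-12-oxododeca-2,6,10-trien-1-yl acetate; 4 allenylboronic acid pinacol ester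
Product: 7 (2E,6E,10E,12S,13R)-12,13-dihydroxy-3,7,11-trimethylpentadeca-2,6,10,14-tetraen-1-yl acetate, via (E)-γ-borylallylborane 5 (not isolated), via borinate boronate adduct 6 (not isolated)
Conditions: (+)-Ipc2BH, 4, Et2O, 0 °C to rt; 3, −78 °C; then NaBO3·4H2O, THF–H2O, rt
Reagents that add atoms: (+)-diisopinocampheylborane (its boron and Ipc groups stay only in 5 and 6), B([C@H]1C[C@H]2C[C@@H]([C@@H]1C)C2(C)C)[C@H]1C[C@H]2C[C@@H]([C@@H]1C)C2(C)C; sodium perborate, [Na+].[Na+].O[B-]1(O)OO[B-](O)(O)OO1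
Why: Allene hydroboration gives after boratropic equilibration the (E)-γ-borylallylborane, whose allylboration of the enal through a closed Zimmerman–Traxler chair sets the anti relationship while the Ipc groups derived from (−)-α-pinene select the aldehyde face that leads to 12'S, and the stereoretentive C–B oxidation then fixes 13'R.

Step 4
Reactants: 7 (2E,6E,10E,12S,13R)-12,13-dihydroxy-3,7,11-trimethylpentadeca-2,6,10,14-tetraen-1-yl acetate; 8 2-methyl-2-butene
Product: 9 (2E,6E,10E,12S,13R)-12,13-dihydroxy-3,7,11,15-tetramethylhexadeca-2,6,10,14-tetraen-1-yl acetate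
Conditions: second-generation Ru metathesis catalyst with chelating isopropoxybenzylidene (5 mol %), 8 (excess), CH2Cl2, 40 °C, sealed tube
Reagents that add atoms: none
Why: Olefin cross metathesis should engage only the monosubstituted vinyl group, since the trisubstituted chain olefins are too hindered to enter the catalytic cycle, and exchange its CH2 terminus for the isopropylidene unit without touching the stereocentres.

Step 5
Reactants: 9 (2E,6E,10E,12S,13R)-12,13-dihydroxy-3,7,11,15-tetramethylhexadeca-2,6,10,14-tetraen-1-yl acetate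
Product: 10 A–OAc, (2E,6E,10E,12S,13R)-12,13-bis(tert-butyldimethylsilyloxy)-3,7,11,15-tetramethylhexadeca-2,6,10,14-tetraen-1-yl acetate
Conditions: TBSOTf (2.5 equiv), 2,6-lutidine, CH2Cl2, −78 to 0 °C
Reagents that add atoms: tert-butyldimethylsilyl triflate, CC(C)(C)[Si](C)(C)OS(=O)(=O)C(F)(F)F
Why: Silylation with the reactive triflate should cap both hindered allylic carbinols as fluoride-labile ethers, which avoids any acidic unmasking of the ionisable bis-allylic diol at the end.

Step 6
Reactants: 11 (S)-1,2-epoxy-5-hexene; 12 methyl propiolate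
Product: 13 methyl (5S)-5-hydroxynon-8-en-2-ynoate
Conditions: 12, n-BuLi, THF, −78 °C; BF3·OEt2; then 11, −78 °C
Reagents that add atoms: none
Why: Lewis acid assisted SN2 opening of the terminal epoxide by the lithium acetylide occurs at the unsubstituted carbon C6, so the purchased C5 stereocentre is retained.

Step 7
Reactants: 13 methyl (5S)-5-hydroxynon-8-en-2-ynoate
Product: 15 (6S)-6-(but-3-en-1-yl)-4-(tributylstannyl)-5,6-dihydro-2H-pyran-2-one, via (E)-β-stannyl hydroxy enoate 14 (not isolated)
Conditions: Bu3SnH, LDA, THF, −78 to 0 °C; CuBr·SMe2, −78 °C; 13, MeOH, −78 °C; aq NH4Cl; then PPTS (cat.), CH2Cl2, rt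
Reagents that add atoms: tributyltin hydride, CCCC[SnH](CCCC)CCCC
Why: syn-Stannylcupration of the ynoate under kinetic protonation places tin on the β-carbon C1 and the C6 arm cis to the ester, so that the δ-hydroxy group closes the dihydropyranone by lactonisation.

Step 8
Reactants: 15 (6S)-6-(but-3-en-1-yl)-4-(tributylstannyl)-5,6-dihydro-2H-pyran-2-one
Product: 16 3-[(2S)-6-oxo-4-(tributylstannyl)-3,6-dihydro-2H-pyran-2-yl]propanal
Conditions: OsO4 (2 mol %), NaIO4, 2,6-lutidine, dioxane–H2O, rt
Reagents that add atoms: osmium tetroxide (catalytic O carrier), O=[Os](=O)(=O)=O; sodium periodate, [Na+].[O-]I(=O)(=O)=O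
Why: Lemieux–Johnson cleavage should select the electron-rich monosubstituted olefin over the electron-poor and hindered β-stannyl enoate and give the aldehyde C2.

Step 9
Reactants: 10 A–OAc; 16 3-[(2S)-6-oxo-4-(tributylstannyl)-3,6-dihydro-2H-pyran-2-yl]propanal
Product: 17 3-[(2S)-4-A-6-oxo-3,6-dihydro-2H-pyran-2-yl]propanal
Conditions: Pd2(dba)3 (5 mol %), LiCl (3 equiv), DMF, rt to 40 °C
Reagents that add atoms: none
Why: Stille coupling through the π-allylpalladium complex of the primary allylic acetate should form the C1–C1' bond at the less hindered allyl terminus with retention of the 2'E geometry, under neutral conditions that spare the aldehyde, the lactone and the allylic silyl ethers.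

Step 10
Reactants: 17 3-[(2S)-4-A-6-oxo-3,6-dihydro-2H-pyran-2-yl]propanal
Product: 18 (1S,5R)-5-A-2-oxabicyclo[3.3.1]nonane-3,6-dione
Conditions: 2-(pentafluorophenyl)-6,7-dihydro-5H-pyrrolo[2,1-c][1,2,4]triazolium tetrafluoroborate (20 mol %), i-Pr2NEt (20 mol %), toluene (0.02 M), 40–60 °C
Reagents that add atoms: none
Why: The triazolylidene adds to the aldehyde C2 and proton transfer gives the Breslow intermediate, an acyl anion equivalent that adds 1,4 to C1, the β-carbon of the unsaturated lactone, after which α-protonation and loss of the carbene give the γ-keto lactone (intramolecular Stetter reaction). The closest known reaction type is the intramolecular Stetter reaction of aliphatic aldehydes with β,β-disubstituted enoates, which gives α-quaternary cycloalkanones bearing a CH2CO2R arm. The carbocycle closes in the 6-exo-trig mode (C2 onto C1, the enoate α-carbon stays outside the new ring) and the product is the strain-free chair–chair 2-oxabicyclo[3.3.1]nonane. The only new stereocentre, quaternary C1, is controlled by C5: the three-carbon tether on (S)-C5 must stand pseudo-axial and can reach C1 only from its own face of the lactone, so the acetate arm and the C5 oxygen end up cis-1,3 in the lactone bridge and chain A is pushed to the other face, which is 1R in target locants. The step needs acyl anion addition to win over γ-deprotonation at the skipped-diene CH2 (C1') and over eliminative opening of the dihydropyranone. A catalytic weak amine base with an electron-poor N-C6F5 azolium salt keeps the medium too weakly basic for both, and the trisubstituted chain olefins are not acceptors.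

Step 11
Reactants: 18 (1S,5R)-5-A-2-oxabicyclo[3.3.1]nonane-3,6-dione
Product: 19 methyl 2-[(1R,5S)-1-A-5-hydroxy-2-oxocyclohexyl]acetate
Conditions: K2CO3 (0.3 equiv), MeOH, 0 °C
Reagents that add atoms: methanol, CO
Why: Base-catalysed transesterification opens the bridged δ-lactone, whose closure needs a 1,3-diaxial arrangement, to the methyl ester and the free C5 carbinol without touching the quaternary centre.

Step 12
Reactants: 19 methyl 2-[(1R,5S)-1-A-5-hydroxy-2-oxocyclohexyl]acetate
Product: 21 methyl 2-[(1R)-1-A-2,5-dioxocyclohex-3-en-1-yl]acetate, via saturated 1,4-dione 20 (not isolated)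
Conditions: IBX (4 equiv), DMSO, rt then 65 °C
Reagents that add atoms: none
Why: IBX first oxidises the C5 carbinol, which erases the relay stereocentre, and then dehydrogenates the 1,4-dione by way of its enol, a process that can only occur across C3–C4 because C6 is flanked by the quaternary C1.

Step 13
Reactants: 21 methyl 2-[(1R)-1-A-2,5-dioxocyclohex-3-en-1-yl]acetate
Product: 22 methyl 2-{(1R)-1-[(2E,6E,10E,12S,13R)-12,13-dihydroxy-3,7,11,15-tetramethylhexadeca-2,6,10,14-tetraen-1-yl]-2,5-dioxocyclohex-3-en-1-yl}acetate (target)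
Conditions: HF·pyridine, pyridine, THF, 0 °C to rt
Reagents that add atoms: none
Why: Fluoride-mediated desilylation under buffered conditions should free the 12',13'-diol without ionising the allylic C–O bonds or adding to the enedione.

## Compound list

1 | (2E,6E)-farnesyl acetate | CC(=O)OC/C=C(\C)CC/C=C(\C)CCC=C(C)C | starting material
2 | (2E,6E,10E)-12-hydroxy-3,7,11-trimethyldodeca-2,6,10-trien-1-yl acetate | CC(=O)OC/C=C(\C)CC/C=C(\C)CC/C=C(\C)CO | intermediate
3 | (2E,6E,10E)-3,7,11-trimethyl-12-oxododeca-2,6,10-trien-1-yl acetate | CC(=O)OC/C=C(\C)CC/C=C(\C)CC/C=C(\C)C=O | intermediate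
4 | allenylboronic acid pinacol ester | C=C=CB1OC(C)(C)C(C)(C)O1 | starting material
5 | (E)-3-(pinacolatoboryl)allyl-bis[(+)-isopinocampheyl]borane | CC1(C)OB(/C=C/CB([C@H]2C[C@H]3C[C@@H]([C@@H]2C)C3(C)C)[C@H]2C[C@H]3C[C@@H]([C@@H]2C)C3(C)C)OC1(C)C | intermediate
6 | 12-O-(diisopinocampheylboryl)-13-(pinacolatoboryl) adduct of 3 | CC(=O)OC/C=C(\C)CC/C=C(\C)CC/C=C(\C)[C@H](OB([C@H]1C[C@H]2C[C@@H]([C@@H]1C)C2(C)C)[C@H]1C[C@H]2C[C@@H]([C@@H]1C)C2(C)C)[C@H](B1OC(C)(C)C(C)(C)O1)C=C | intermediate
7 | (2E,6E,10E,12S,13R)-12,13-dihydroxy-3,7,11-trimethylpentadeca-2,6,10,14-tetraen-1-yl acetate | CC(=O)OC/C=C(\C)CC/C=C(\C)CC/C=C(\C)[C@H](O)[C@H](O)C=C | intermediate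
8 | 2-methyl-2-butene | CC=C(C)C | starting material
9 | (2E,6E,10E,12S,13R)-12,13-dihydroxy-3,7,11,15-tetramethylhexadeca-2,6,10,14-tetraen-1-yl acetate | CC(=O)OC/C=C(\C)CC/C=C(\C)CC/C=C(\C)[C@H](O)[C@H](O)C=C(C)C | intermediate
10 | A–OAc, bis-TBS ether of 9 | CC(=O)OC/C=C(\C)CC/C=C(\C)CC/C=C(\C)[C@H](O[Si](C)(C)C(C)(C)C)[C@H](O[Si](C)(C)C(C)(C)C)C=C(C)C | intermediate
11 | (S)-1,2-epoxy-5-hexene | C=CCC[C@H]1CO1 | starting material
12 | methyl propiolate | C#CC(=O)OC | starting material
13 | methyl (5S)-5-hydroxynon-8-en-2-ynoate | C=CCC[C@H](O)CC#CC(=O)OC | intermediate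
14 | methyl (2E,5S)-5-hydroxy-3-(tributylstannyl)nona-2,8-dienoate | C=CCC[C@H](O)C/C([Sn](CCCC)(CCCC)CCCC)=C\C(=O)OC | intermediate
15 | (6S)-6-(but-3-en-1-yl)-4-(tributylstannyl)-5,6-dihydro-2H-pyran-2-one | C=CCC[C@H]1CC([Sn](CCCC)(CCCC)CCCC)=CC(=O)O1 | intermediate
16 | 3-[(2S)-6-oxo-4-(tributylstannyl)-3,6-dihydro-2H-pyran-2-yl]propanal | O=CCC[C@H]1CC([Sn](CCCC)(CCCC)CCCC)=CC(=O)O1 | intermediate
17 | 3-[(2S)-4-A-6-oxo-3,6-dihydro-2H-pyran-2-yl]propanal | O=CCC[C@H]1CC(C/C=C(\C)CC/C=C(\C)CC/C=C(\C)[C@H](O[Si](C)(C)C(C)(C)C)[C@H](O[Si](C)(C)C(C)(C)C)C=C(C)C)=CC(=O)O1 | intermediate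
18 | (1S,5R)-5-A-2-oxabicyclo[3.3.1]nonane-3,6-dione | O=C1C[C@@]2(C/C=C(\C)CC/C=C(\C)CC/C=C(\C)[C@H](O[Si](C)(C)C(C)(C)C)[C@H](O[Si](C)(C)C(C)(C)C)C=C(C)C)C[C@H](CCC2=O)O1 | intermediate
19 | methyl 2-[(1R,5S)-1-A-5-hydroxy-2-oxocyclohexyl]acetate | COC(=O)C[C@@]1(C/C=C(\C)CC/C=C(\C)CC/C=C(\C)[C@H](O[Si](C)(C)C(C)(C)C)[C@H](O[Si](C)(C)C(C)(C)C)C=C(C)C)C[C@@H](O)CCC1=O | intermediate
20 | methyl 2-[(1R)-1-A-2,5-dioxocyclohexyl]acetate | COC(=O)C[C@@]1(C/C=C(\C)CC/C=C(\C)CC/C=C(\C)[C@H](O[Si](C)(C)C(C)(C)C)[C@H](O[Si](C)(C)C(C)(C)C)C=C(C)C)CC(=O)CCC1=O | intermediate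
21 | methyl 2-[(1R)-1-A-2,5-dioxocyclohex-3-en-1-yl]acetate | COC(=O)C[C@@]1(C/C=C(\C)CC/C=C(\C)CC/C=C(\C)[C@H](O[Si](C)(C)C(C)(C)C)[C@H](O[Si](C)(C)C(C)(C)C)C=C(C)C)CC(=O)C=CC1=O | intermediate
22 | methyl 2-{(1R)-1-[(2E,6E,10E,12S,13R)-12,13-dihydroxy-3,7,11,15-tetramethylhexadeca-2,6,10,14-tetraen-1-yl]-2,5-dioxocyclohex-3-en-1-yl}acetate | COC(=O)C[C@@]1(C/C=C(\C)CC/C=C(\C)CC/C=C(\C)[C@H](O)[C@H](O)C=C(C)C)CC(=O)C=CC1=O | target

## Step count and risks

Total step count: 13.
Longest linear sequence: 10 steps (steps 1–5 and 9–13).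

Steps most likely to fail:

**Step 10 (key step).** The Breslow intermediate may add too slowly to the fully substituted β-carbon, whose tether lies cis to the lactone carbonyl. Aldehyde self-condensation, base-induced migration of the skipped diene into conjugation, or eliminative opening of the dihydropyranone could then take over.

The fallback sets out from 17 and comes back at 18, and it replaces the polar acyl anion by an acyl radical:
- Pinnick oxidation (NaClO2, NaH2PO4, 2-methyl-2-butene, t-BuOH–H2O) should give the carboxylic acid F1.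
- (PhSe)2 and PBu3 should give the phenyl selenoester F2.
- Slow addition of Bu3SnH and AIBN in benzene at 80 °C should generate the nucleophilic acyl radical. It closes 6-exo onto C1 from the only face the tether can reach and gives 18 after hydrogen transfer to the α-lactone radical.

**Step 9.** Slow transmetalation of the electron-poor β-stannyl enoate may leave the π-allylpalladium complex time for β-hydride elimination. It may also allow syn/anti isomerisation, which would erode the 2'E geometry.

The fallback sets out from 16 and 10 and comes back at 17, and it reverses the polarity of the partners: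
- Iododestannylation of 16 (I2, CH2Cl2, 0 °C) should give the 4-iodo dihydropyranone F3.
- Palladium-catalysed borylation of 10 with B2pin2 (Pd2(dba)3, DMSO, 50 °C) should give the (E)-allylboronate F4.
- A linear-selective Suzuki–Miyaura coupling of the two (Pd with a bulky biarylphosphine, K3PO4, THF–H2O) should give 17.

**Step 12.** The dehydrogenation may stall after the alcohol oxidation. At the temperature it needs, oxidative attack on the allylic positions of the chain may also set in.

The fallback sets out from 19 and comes back at 21: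
- Dess–Martin oxidation at rt should give 20, now isolated.
- TMSOTf and Et3N should give the conjugated bis(silyl dienol ether) F5.
- Pd(OAc)2 in MeCN (Saegusa–Ito oxidation) should give 21 at rt.

## Further compounds

F1 | step 10 | 3-[(2S)-4-A-6-oxo-3,6-dihydro-2H-pyran-2-yl]propanoic acid | OC(=O)CC[C@H]1CC(C/C=C(\C)CC/C=C(\C)CC/C=C(\C)[C@H](O[Si](C)(C)C(C)(C)C)[C@H](O[Si](C)(C)C(C)(C)C)C=C(C)C)=CC(=O)O1
F2 | step 10 | Se-phenyl 3-[(2S)-4-A-6-oxo-3,6-dihydro-2H-pyran-2-yl]propaneselenoate | O=C(CC[C@H]1CC(C/C=C(\C)CC/C=C(\C)CC/C=C(\C)[C@H](O[Si](C)(C)C(C)(C)C)[C@H](O[Si](C)(C)C(C)(C)C)C=C(C)C)=CC(=O)O1)[Se]c1ccccc1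
F3 | step 9 | 3-[(2S)-4-iodo-6-oxo-3,6-dihydro-2H-pyran-2-yl]propanal | O=CCC[C@H]1CC(I)=CC(=O)O1
F4 | step 9 | 2-A-4,4,5,5-tetramethyl-1,3,2-dioxaborolane | CC1(C)OB(C/C=C(\C)CC/C=C(\C)CC/C=C(\C)[C@H](O[Si](C)(C)C(C)(C)C)[C@H](O[Si](C)(C)C(C)(C)C)C=C(C)C)OC1(C)C
F5 | step 12 | methyl 2-[(1R)-1-A-2,5-bis(trimethylsilyloxy)cyclohexa-2,4-dien-1-yl]acetate | COC(=O)C[C@@]1(C/C=C(\C)CC/C=C(\C)CC/C=C(\C)[C@H](O[Si](C)(C)C(C)(C)C)[C@H](O[Si](C)(C)C(C)(C)C)C=C(C)C)CC(O[Si](C)(C)C)=CC=C1O[Si](C)(C)C
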